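Ring B of the phthalide (C3a, C4, C5, C6, C7, C7a) is a resorcinol whose oxygens sit on C5 and C7 and whose C7a carries the carboxyl carbon C1; it is therefore the dehydrogenated form of a 2,4-dioxocyclohexanecarboxylate. Everything rests on cutting C7a–C3a and C5–C6. One operation, a conjugate addition followed by a Claisen ring closure, joins a 4-substituted acetoacetate that already holds the C6 oxymethyl carbon as a silyl ether to a but-2-enoate that holds C3 as a dimethyl acetal, and delivers the six-membered ring with every substituent in place. Dehydrogenation, lactol masking, esterification and an enzymatic resolution of C3 follow.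

Key step: step 3

Assumption 1: the stereocentre of the target is (3R) in phthalide numbering; as a lactol it can epimerise through the ring-opened 2-formylbenzoic acid, so it is fixed on the configurationally stable acetate 20 and released only in the last step under neutral, anhydrous conditions, and the product is to be handled cold and kept dry.
Assumption 2: (triisopropylsiloxy)methyl chloride 5 is taken as a commercial reagent.

Design notes:
- Keto ester 6 is made in one step by γ-alkylation of the acetoacetate dianion, which avoids free methyl 5-hydroxy-3-oxopentanoate (prone to lactonisation and loss of formaldehyde).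
- A trialkylsilyl ether is kept on the oxymethyl group because a trialkylsilanolate is a poorer leaving group than an arylsilanolate and the ether is removed later with buffered fluoride.
- The ring-forming step is run with KOtBu in THF, not with an alkoxide in its alcohol, so that no methanol or methoxide pool can exchange the silyloxy group by elimination and re-addition.

Step 1
Reactants: 1 2,2-dimethoxyacetaldehyde (60% aqueous solution); 2 trimethyl phosphonoacetate
Product: 3 methyl (E)-4,4-dimethoxybut-2-enoate
Conditions: K2CO3 (2 equiv), H2O–THF, 0 to 23 °C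
Reagents that add atoms: none
Why: Horner–Wadsworth–Emmons olefination of an unhindered aldehyde with a stabilised phosphonate under mild aqueous carbonate conditions should give the (E)-enoate, and the acetal is inert to base.

Step 2
Reactants: 4 methyl acetoacetate; 5 (triisopropylsiloxy)methyl chloride
Product: 6 methyl 3-oxo-5-[(triisopropylsilyl)oxy]pentanoate
Conditions: LiN(iPr)2 (2.1 equiv), THF, 0 °C; then 5, −78 to 0 °C; aq NH4Cl
Reagents that add atoms: none
Why: γ-Alkylation of a β-keto ester dianion, in which the terminal and most basic carbanion of the dilithium dianion of 4 displaces chloride from the reactive α-chloro ether in an SN2 reaction and so installs the silyl-protected oxymethyl carbon without passing through the free β-hydroxy ketone.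

Step 3
Reactants: 6 methyl 3-oxo-5-[(triisopropylsilyl)oxy]pentanoate; 3 methyl (E)-4,4-dimethoxybut-2-enoate
Product: 8 methyl 6-(dimethoxymethyl)-2,4-dioxo-3-{[(triisopropylsilyl)oxy]methyl}cyclohexane-1-carboxylate, via Michael adduct diester 7 (not isolated)
Conditions: KOtBu (1.05 equiv), THF, 0 °C; then 3 (1.2 equiv), 0 to 23 °C; cold aq NaH2PO4 (pH 4 to 5)
Reagents that add atoms: none
Why: The potassium enolate of the ester–ketone methylene of 6, the most acidic site, adds to the β-carbon of enoate 3 and forms C7a–C3a; after proton transfer the ketone α′-carbon of 7, the one bearing the silyloxymethyl group, attacks the remote ester, expels methoxide and forms C6–C5. The closest known reaction type is the Michael–Dieckmann annulation of acetoacetates with crotonates that gives dihydroorsellinates. The ring closes in the 6-(enolexo)-exo-trig mode, the only one available because every other enolate–carbonyl pairing in 7 would give a four-membered ring. Three stereocentres (C1, C3 and C6 of the cyclohexane) arise without control as a mixture, which is harmless because all of them become trigonal on aromatisation. The selectivity needed is chemoselectivity against β-elimination of the silyloxy group: stoichiometric tert-butoxide in an aprotic solvent holds 6 wholly as its C2 enolate before the Michael step, supplies no alcohol pool that could add to an eliminated vinyl ketone, and lets the product rest as the weakly basic dione enolate.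

Step 4
Reactants: 8 methyl 6-(dimethoxymethyl)-2,4-dioxo-3-{[(triisopropylsilyl)oxy]methyl}cyclohexane-1-carboxylate
Product: 11 methyl 6-(dimethoxymethyl)-2,4-dihydroxy-3-{[(triisopropylsilyl)oxy]methyl}benzoate, via C1 phenylselenide 9 (not isolated), via selenoxide 10 (not isolated)
Conditions: LiN(SiMe3)2 (2.2 equiv), THF, −78 °C; PhSeCl (1.05 equiv), −78 °C; then AcOH, 30% H2O2, 0 to 23 °C
Reagents that add atoms: none
Why: α-Selenenylation and selenoxide syn-elimination, in which the ester-stabilised C1 carbanion of the dianion of 8 is the more nucleophilic site and should take up selenium anti to the C6 acetal, so that the selenoxide finds the cis C6 hydrogen, eliminates to the C1–C6 alkene near room temperature, and the cyclohexenedione tautomerises to the resorcinol without harm to the silyl ether or the acetal.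

Step 5
Reactants: 11 methyl 6-(dimethoxymethyl)-2,4-dihydroxy-3-{[(triisopropylsilyl)oxy]methyl}benzoate
Product: 12 methyl 6-(dimethoxymethyl)-2-hydroxy-4-methoxy-3-{[(triisopropylsilyl)oxy]methyl}benzoate
Conditions: MeI (1.1 equiv), K2CO3 (1.1 equiv), acetone, 23 °C
Reagents that add atoms: iodomethane, CI
Why: Williamson ether synthesis under weak base, selective because the C4 hydroxyl (the future C5 oxygen) is the more acidic one and the only one not held in a hydrogen bond to the ester carbonyl, as in the mono-O-methylation of orsellinates.

Step 6
Reactants: 12 methyl 6-(dimethoxymethyl)-2-hydroxy-4-methoxy-3-{[(triisopropylsilyl)oxy]methyl}benzoate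
Product: 13 rac-7-hydroxy-3,5-dimethoxy-6-{[(triisopropylsilyl)oxy]methyl}isobenzofuran-1(3H)-one
Conditions: camphorsulfonic acid (0.1 equiv), MeOH–H2O (20:1), 23 °C; NaHCO3
Reagents that add atoms: water, O
Why: Acid-catalysed conversion of a normal ester into a pseudo ester, in which the oxocarbenium ion from the acetal is captured by the neighbouring ester carbonyl through a five-membered transition state and water turns the cyclic dialkoxycarbenium ion into the lactone with loss of methanol, the new C3 acetal centre forming as a racemate because nothing differentiates its two faces.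

Step 7
Reactants: 13 rac-7-hydroxy-3,5-dimethoxy-6-{[(triisopropylsilyl)oxy]methyl}isobenzofuran-1(3H)-one
Product: 14 rac-7-hydroxy-6-(hydroxymethyl)-3,5-dimethoxyisobenzofuran-1(3H)-one
Conditions: Bu4NF (1.2 equiv), AcOH (1.2 equiv), THF, 0 to 23 °C
Reagents that add atoms: none
Why: Fluoride-induced desilylation driven by the strong Si–F bond, buffered with acetic acid so that the base-labile pseudo ester and the chelated phenol are not disturbed.

Step 8
Reactants: 15 methyl 2,4-dihydroxy-3,6-dimethylbenzoate
Product: 16 methyl 2-hydroxy-4-methoxy-3,6-dimethylbenzoate (methyl rhizonate)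
Conditions: MeI (1.1 equiv), K2CO3 (1.1 equiv), acetone, 40 °C
Reagents that add atoms: iodomethane, CI
Why: Williamson ether synthesis selective for the more acidic, non-chelated C4 hydroxyl para to the ester, the C2 hydroxyl being held by a hydrogen bond to the carbonyl group.

Step 9
Reactants: 16 methyl 2-hydroxy-4-methoxy-3,6-dimethylbenzoate
Product: 17 2-hydroxy-4-methoxy-3,6-dimethylbenzoic acid (rhizonic acid)
Conditions: KOH (5 equiv), DMSO–H2O (4:1), 80 °C; then 1 M HCl, 0 °C
Reagents that add atoms: potassium hydroxide, [K+].[OH-]
Why: Saponification of a hindered benzoate under forcing conditions in a dipolar solvent, followed by cold acidification so that the electron-rich salicylic acid does not decarboxylate.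

Step 10
Reactants: 14 rac-7-hydroxy-6-(hydroxymethyl)-3,5-dimethoxyisobenzofuran-1(3H)-one; 17 2-hydroxy-4-methoxy-3,6-dimethylbenzoic acid
Product: 18 rac-(7-hydroxy-3,5-dimethoxy-1-oxo-1,3-dihydroisobenzofuran-6-yl)methyl 2-hydroxy-4-methoxy-3,6-dimethylbenzoate
Conditions: PPh3 (1.3 equiv), DIAD (1.3 equiv), 17 (1.2 equiv), THF, 0 to 23 °C
Reagents that add atoms: none
Why: Mitsunobu esterification, in which the primary benzylic alcohol is activated at oxygen and displaced by the carboxylate, so that the hindered carbonyl group of 17 is never attacked and the carboxylic acid, far more acidic than either hydrogen-bonded phenol, should be the only pronucleophile that reacts.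

Step 11
Reactants: 18 rac-(7-hydroxy-3,5-dimethoxy-1-oxo-1,3-dihydroisobenzofuran-6-yl)methyl 2-hydroxy-4-methoxy-3,6-dimethylbenzoate
Product: 19 rac-(3,7-dihydroxy-5-methoxy-1-oxo-1,3-dihydroisobenzofuran-6-yl)methyl 2-hydroxy-4-methoxy-3,6-dimethylbenzoate
Conditions: 1 M HCl–THF (1:3), 40 °C
Reagents that add atoms: water, O
Why: Acid-catalysed hydrolysis of the cyclic mixed acetal to the lactol in a large excess of water, at an acidity expected to be too low to ionise the benzylic ester whose ring is deactivated by the lactone carbonyl group, the lactol forming as a racemate.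

Step 12
Reactants: 19 rac-(3,7-dihydroxy-5-methoxy-1-oxo-1,3-dihydroisobenzofuran-6-yl)methyl 2-hydroxy-4-methoxy-3,6-dimethylbenzoate
Product: 20 [(3R)-3-acetoxy-7-hydroxy-5-methoxy-1-oxo-1,3-dihydroisobenzofuran-6-yl]methyl 2-hydroxy-4-methoxy-3,6-dimethylbenzoate
Conditions: immobilised Burkholderia cepacia lipase, vinyl acetate (5 equiv), MTBE, 40 °C
Reagents that add atoms: vinyl acetate, C=COC(C)=O
Why: Lipase-catalysed acylative dynamic kinetic resolution of a lactol, in which the enantiomers of 19 interconvert through the ring-opened formyl acid while the chiral active site acetylates only one of them, expected to be the (R)-lactol by the empirical size rule for lipases (fused arene as the large and lactone oxygen as the medium substituent), while the irreversible acyl donor and the inertness of chelated phenols towards the enzyme secure chemoselectivity.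

Step 13
Reactants: 20 [(3R)-3-acetoxy-7-hydroxy-5-methoxy-1-oxo-1,3-dihydroisobenzofuran-6-yl]methyl 2-hydroxy-4-methoxy-3,6-dimethylbenzoate
Product: 21 [(3R)-3,7-dihydroxy-5-methoxy-1-oxo-1,3-dihydroisobenzofuran-6-yl]methyl 2-hydroxy-4-methoxy-3,6-dimethylbenzoate
Conditions: immobilised Burkholderia cepacia lipase, n-BuOH (5 equiv), MTBE, 20 °C; filtration, evaporation below 25 °C
Reagents that add atoms: none
Why: Lipase-catalysed transesterification of the acetate with butanol, for which 20 is the matched enantiomer, cleaves the acyl–oxygen bond and leaves the C3–O bond untouched, so the (R) configuration should be retained, and the neutral, base-free medium spares the hindered rhizonate ester and the lactone.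

Compound list
1 | 2,2-dimethoxyacetaldehyde | COC(OC)C=O | starting material
2 | trimethyl phosphonoacetate | COC(=O)CP(=O)(OC)OC | starting material
3 | methyl (E)-4,4-dimethoxybut-2-enoate | COC(OC)/C=C/C(=O)OC | intermediate
4 | methyl acetoacetate | COC(=O)CC(C)=O | starting material
5 | (triisopropylsiloxy)methyl chloride | ClCO[Si](C(C)C)(C(C)C)C(C)C | starting material
6 | methyl 3-oxo-5-[(triisopropylsilyl)oxy]pentanoate | COC(=O)CC(=O)CCO[Si](C(C)C)(C(C)C)C(C)C | intermediate
7 | dimethyl 3-(dimethoxymethyl)-2-{3-[(triisopropylsilyl)oxy]propanoyl}pentanedioate (Michael adduct, diastereomer mixture, not isolated) | COC(=O)CC(C(OC)OC)C(C(=O)OC)C(=O)CCO[Si](C(C)C)(C(C)C)C(C)C | intermediate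
8 | methyl 6-(dimethoxymethyl)-2,4-dioxo-3-{[(triisopropylsilyl)oxy]methyl}cyclohexane-1-carboxylate (mixture of diastereomers and enol forms) | COC(=O)C1C(=O)C(CO[Si](C(C)C)(C(C)C)C(C)C)C(=O)CC1C(OC)OC | intermediate
9 | methyl 6-(dimethoxymethyl)-2,4-dioxo-1-(phenylselanyl)-3-{[(triisopropylsilyl)oxy]methyl}cyclohexane-1-carboxylate (selenium trans to the C6 acetal, not isolated) | COC(=O)C1([Se]c2ccccc2)C(=O)C(CO[Si](C(C)C)(C(C)C)C(C)C)C(=O)CC1C(OC)OC | intermediate
10 | methyl 6-(dimethoxymethyl)-2,4-dioxo-1-(phenylseleninyl)-3-{[(triisopropylsilyl)oxy]methyl}cyclohexane-1-carboxylate (selenoxide, not isolated) | COC(=O)C1([Se](=O)c2ccccc2)C(=O)C(CO[Si](C(C)C)(C(C)C)C(C)C)C(=O)CC1C(OC)OC | intermediate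
11 | methyl 6-(dimethoxymethyl)-2,4-dihydroxy-3-{[(triisopropylsilyl)oxy]methyl}benzoate | COC(=O)c1c(O)c(CO[Si](C(C)C)(C(C)C)C(C)C)c(O)cc1C(OC)OC | intermediate
12 | methyl 6-(dimethoxymethyl)-2-hydroxy-4-methoxy-3-{[(triisopropylsilyl)oxy]methyl}benzoate | COC(=O)c1c(O)c(CO[Si](C(C)C)(C(C)C)C(C)C)c(OC)cc1C(OC)OC | intermediate
13 | rac-7-hydroxy-3,5-dimethoxy-6-{[(triisopropylsilyl)oxy]methyl}isobenzofuran-1(3H)-one | COC1OC(=O)c2c(O)c(CO[Si](C(C)C)(C(C)C)C(C)C)c(OC)cc21 | intermediate
14 | rac-7-hydroxy-6-(hydroxymethyl)-3,5-dimethoxyisobenzofuran-1(3H)-one | COC1OC(=O)c2c(O)c(CO)c(OC)cc21 | intermediate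
15 | methyl 2,4-dihydroxy-3,6-dimethylbenzoate | COC(=O)c1c(C)cc(O)c(C)c1O | starting material
16 | methyl 2-hydroxy-4-methoxy-3,6-dimethylbenzoate (methyl rhizonate) | COC(=O)c1c(C)cc(OC)c(C)c1O | intermediate
17 | 2-hydroxy-4-methoxy-3,6-dimethylbenzoic acid (rhizonic acid) | COc1cc(C)c(C(=O)O)c(O)c1C | intermediate
18 | rac-(7-hydroxy-3,5-dimethoxy-1-oxo-1,3-dihydroisobenzofuran-6-yl)methyl 2-hydroxy-4-methoxy-3,6-dimethylbenzoate | COc1cc(C)c(C(=O)OCc2c(OC)cc3c(c2O)C(=O)OC3OC)c(O)c1C | intermediate
19 | rac-(3,7-dihydroxy-5-methoxy-1-oxo-1,3-dihydroisobenzofuran-6-yl)methyl 2-hydroxy-4-methoxy-3,6-dimethylbenzoate | COc1cc(C)c(C(=O)OCc2c(OC)cc3c(c2O)C(=O)OC3O)c(O)c1C | intermediate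
20 | [(3R)-3-acetoxy-7-hydroxy-5-methoxy-1-oxo-1,3-dihydroisobenzofuran-6-yl]methyl 2-hydroxy-4-methoxy-3,6-dimethylbenzoate | COc1cc(C)c(C(=O)OCc2c(OC)cc3c(c2O)C(=O)O[C@H]3OC(C)=O)c(O)c1C | intermediate
21 | [(3R)-3,7-dihydroxy-5-methoxy-1-oxo-1,3-dihydroisobenzofuran-6-yl]methyl 2-hydroxy-4-methoxy-3,6-dimethylbenzoate (CNP0398000.1) | COc1cc(C)c(C(=O)OCc2c(OC)cc3c(c2O)C(=O)O[C@H]3O)c(O)c1C | target

Total step count: 13.
Longest linear sequence: 10 steps (steps 2, 3, 4, 5, 6, 7, 10, 11, 12, 13).

Steps most likely to fail

Step 3. The silyloxy group may be lost by β-elimination from the ketone α′-enolate, before or after the conjugate addition, and the vinyl ketone so formed may condense with further enolate; the conjugate addition to the β-substituted enoate may also be slow. The fallback forms the same two ring bonds in the opposite order, sets out from 3 and 6 and returns to the route at 8. Ester 3 is converted with MeNH(OMe)·HCl and iPrMgCl in THF at −20 °C into (E)-N,4,4-trimethoxy-N-methylbut-2-enamide F1. The dilithium dianion of 6 (LiN(iPr)2, THF, −78 °C, a temperature at which β-silyloxy enolates persist) is acylated at its C4 carbon by F1 to give methyl (E)-8,8-dimethoxy-3,5-dioxo-4-{[(triisopropylsilyl)oxy]methyl}oct-6-enoate F2. A catalytic amount of K2CO3 in acetonitrile then closes the ring by intramolecular 6-endo-trig Michael addition of C2 to C7 and gives 8.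

Step 12. The enzyme may select poorly or in the wrong sense, or the lactol may racemise too slowly compared with acylation, so that only a simple kinetic resolution results. The fallback replaces the enzyme by a small-molecule catalyst, sets out from 19 and returns at 20. It is an acylative dynamic kinetic resolution with acetic anhydride, a hindered amine (iPr2NEt) and an enantiopure nucleophilic acyl-transfer catalyst of the chiral bicyclic imidazole type in toluene at 0 °C, a reaction known for 3-hydroxyphthalides, with the catalyst enantiomer chosen for the (R)-acetate. No new compound is made.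

Step 4. Selenium may be taken up at the wrong enolate carbon (C3), or the electron-rich resorcinol may be over-oxidised by the selenium by-products. The fallback is direct dehydrogenation by hydride abstraction, sets out from 8 and returns at 11. DDQ (2,3-dichloro-5,6-dicyano-1,4-benzoquinone, 1.1 equiv) in 1,4-dioxane at 60 °C removes the C5/C6 hydrogens through the enol without an α-heteroatom intermediate. No new compound is made.

Further compounds
F1 | step 3 | (E)-N,4,4-trimethoxy-N-methylbut-2-enamide | COC(OC)/C=C/C(=O)N(C)OC
F2 | step 3 | methyl (E)-8,8-dimethoxy-3,5-dioxo-4-{[(triisopropylsilyl)oxy]methyl}oct-6-enoate | COC(=O)CC(=O)C(CO[Si](C(C)C)(C(C)C)C(C)C)C(=O)/C=C/C(OC)OC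
F0 | step 12 | none | none
F0 | step 4 | none | none
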